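The rate constants belong to no real substance; no experiment stands behind them.

Follow the coupling partner.

left-handed substrate 20 mM; solid reagent 16.0 mM; right-handed substrate 20 mM; time 50 min

    coupling partner + right-handed substrate → right-handed product (k1 = 0.0286 M⁻¹ s⁻¹)
    coupling partner + left-handed substrate → left-handed product (k2 = 0.0877 M⁻¹ s⁻¹)
    solid reagent ⇌ coupling partner, rate k3*(cs3 - [coupling partner]) while solid is left; crystals form when [coupling partner] > cs3 (cs3 = 11 mM, k3 = 0.00225 s⁻¹)
    2 coupling partner → self-condensation product (k4 = 0.718 M⁻¹ s⁻¹)

* at 50 min, what has stopped the reaction, if anything has (for what has run out or reacted, a solid counts together with what of it has only dissolved) (forward and back rates have come level / it is still moving / the coupling partner has run out first / all of the left-handed substrate has reacted)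
* conversion of left-handed substrate and right-handed substrate together at 50 min
* amount of left-handed product at 50 min, in percent of the left-handed substrate and right-handed substrate together charged

- coupling partner is single-handed; left-handed substrate and right-handed substrate are mirror images of each other, charged as a racemate, each of them at the stated concentration
- a doubled species enters its step squared and goes two at a time
- as a solid, counted per litre of solution: solid reagent
- at the start none of the solid reagent is in solution
- the reaction counts as stopped when no species that holds the left-handed substrate and right-handed substrate together changes by six tenths of a point or more over the second half of the time
- run time (flask): 50 min
- the handed part of coupling partner does not stay in what it makes, so the products of the two hands are mirror images too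

The two substrates together, at 40.0 mM, exceed the 16.0 mM of solid reagent, so the solid reagent is the limiting reagent, and what you need to know is where each dissolved coupling partner goes. I reckon this from two times. With both substrates near their charge, a dissolved coupling partner couples, pseudo-first-order, once in 7.17 min on average. While solid is left, I take dissolving to balance both losses, which puts [coupling partner] at 2.85 mM in my reckoning, and at that level self-condensation takes it once in 4.07 min, which is the shorter time. So 36.2% is your coupling share, the self-condensation time over the sum of the two times, the part of dissolved coupling partner I expect to end on substrate. The solid is gone after about 14.5 min, well before 50 min, so I expect the coupling partner to run out first, at a conversion of 14.5%, with 10.9% as left-handed product.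

The forecast says the coupling partner has run out first, with 15.5% conversion and 11.4% as left-handed product, on the ground “partner exhausted, mostly by dimerisation”; its conversion stands 1 percentage point above mine.

In the flask, the coupling partner has run out first, with 15.5% converted and 11.4% as left-handed product. At 50.0 min, 0.097% of the charged coupling partner is still there in this flask, solid or dissolved. Now put your coupling share of 36.2% to use on a neighbour flask charged with 27 mM of solid reagent, all else as in the recipe: that share of the charge, taken over the 40.0 mM of both substrates, reckons to 24.4% conversion, and the neighbour flask reaches 23.6%.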